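The readings were generated by integration with made-up constants; noise was put on by code.

Thursday's run ended at 8.00 h with X at 17% and D at 36%, so 47.0% of the charge went elsewhere. Here is what you are taking over.

| setting | Friday's | Thursday's | grey | violet | blue | teal |
|---|---|---|---|---|---|---|
| D | 0.25 M | 0.38 M | 0.50 M | 0.50 M | 0.50 M | 0.50 M |
| temperature | 55 °C | 80 °C | 100 °C |  | 60 °C | 80 °C |
| remark | run made earlier | run made earlier |  | at 100 °C until 1.0 h, from then on at 60 °C |  |  |
| time |  |  | 5.0 h | 5.0 h | 5.0 h | 5.0 h |

| run | time / h | X / % | D / % |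
|---|---|---|---|
| Friday's | 2.50 | 3 | 95 |
| Friday's | 3.00 | 1 | 96 |
| Friday's | 5.00 | 0 | 89 |
| Friday's | 8.00 | 1 | 87 |
| Friday's | 12.0 | 1 | 82 |
| Friday's | 20.0 | 0 | 72 |
| Friday's | 30.0 | 4 | 65 |
| Thursday's | 0.417 | 3 | 92 |
| Thursday's | 1.33 | 4 | 80 |
| Thursday's | 2.50 | 8 | 68 |
| Thursday's | 4.00 | 14 | 57 |
| Thursday's | 5.00 | 12 | 48 |
| Thursday's | 6.00 | 18 | 40 |
| Thursday's | 8.00 | 17 | 36 |

(readings scatter by 1.5 percentage points)

- a species is counted by the D in it: one Q counts as two
- on the list of suspects stand: 2 D -> Q; D <-> Z; Z -> E; D -> X; Z <-> G; G -> J; X -> L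
- in a conversion Z counts as not yet reacted; G counts as reacted

- which flask leads in amount of X, in percent of the D charged ("all alike" within 1.5 percentage points) (grey / violet / blue / teal / all alike)
- how much X is there at the end, in percent of the D charged: grey
- how much X is there at the end, in percent of the D charged: violet
- how much X is there at the end, in percent of the D charged: blue
- how much X is there at the end, in percent of the D charged: teal

On the list of suspects, D goes to X in proportion to D, but to Q in proportion to D squared, so thin D favours X. X's gain over the other loss, times the average D, therefore reads a crossover (a selectivity in concentration units). Thursday's gives 0.0935 M. Friday's gives 0.0266 M, but that is rough, since its X reading of 4% carries a scatter of 1.5 percentage points.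

Keeping the same factor per degree puts grey at 0.255 M, the concentration of D at which the paths to X and to Q use D equally. Grey starts at 0.50 M, above it, so I expect Q to lead at first and X to lead later. Joining the two ends, with c the crossover and a the charge, and taking D to go by these two paths, the share reaching X once D is spent is (c/a) ln((c+a)/c), which I reckon at 55.4% for grey. That share counts X and the L made from it. For teal, with Thursday's crossover, it is 34.6% once its D is spent, less than grey's, so I expect grey to lead. Thursday's last X readings, 18% and 17%, lie within the scatter of each other, so they give no measure of the loss to L. Leave violet's bath alone after the change; as a guide to its cold stretch, Friday's flask, at 55 °C and charged with 0.25 M, read 4% of X at 30.0 h.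

The forecast put grey first, with grey 42%, violet 27%, blue 1% and teal 13%, holding that the plateau “shows little X loss”.

The flasks give grey first, with grey 32.0%, violet 26.2%, blue 1.54% and teal 13.7%.

    2 D → Q (k = 0.680 M⁻¹ h⁻¹, Ea = 68.0 kJ mol⁻¹)
    D ⇌ Z (K = 1.00, k = 0.0230 h⁻¹, Ea = 115 kJ mol⁻¹, ΔH = −90.0 kJ mol⁻¹)
    Z → E (k = 1.30 h⁻¹, Ea = 107 kJ mol⁻¹)
    D → X (k = 0.440 h⁻¹, Ea = 125 kJ mol⁻¹)
    Z ⇌ G (K = 0.780, k = 0.200 h⁻¹, Ea = 110 kJ mol⁻¹, ΔH = −42.0 kJ mol⁻¹)
    G → J (k = 0.360 h⁻¹, Ea = 110 kJ mol⁻¹)
    X → L (k = 0.150 h⁻¹, Ea = 119 kJ mol⁻¹)
    (constants at 100 °C)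

At 5.00 h grey holds X 32.0% and L 22.5%, together 54.5%, with D at 4.3%; my share, reckoned for D spent, was 55.4%. At its start, grey's D use by the path to X over that by the path to Q is 0.65, so its crossover is 0.324 M, above my 0.255 M. Take a neighbour of grey charged with 0.85 M of D, which ends with 3.0% of its D left. Its temperature is grey's, so I keep grey's crossover, and counting that remainder, (c/a) ln((c+a)/(c+d)), with d the concentration of D left, gives 46.2%. The neighbour holds X 25.9% and L 18.9%, together 44.8%.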